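**Plan**

- Retrosynthesis (labdane numbering): cut C8–C17 (enol triflate plus hydroxymethylstannane), then C3–C4 (ring A, radical closure onto a C3 aldehyde), re-form the C4–C7 bond as a cyclobutane, and finally cut C1–C10 and C9–C11 together.
- This leads to (1S,5S)-verbenone, which already contains ring B (C5–C10): its enone is C8(=O)–C9=C10(CH3), the bridgehead beside the alkene is C5, the gem-dimethyl bridge carbon is C4 and the bridgehead beside the carbonyl is C7.
- Forward: a C1–C3 Grignard reagent adds to C10 and the enolate is alkylated at C9 by the C11–C15 iodide in one pot; the cyclobutane is then cleaved (C4–C7) to the C5 isopropenyl group; ring A closes at C3–C4; C17 is added last.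
- Stereochemistry: C5 comes from verbenone; C10 from addition anti to the gem-dimethyl bridge (C1 trans to C4, hence the trans ring fusion); C13 from methyl hydrogen (R)-3-methylglutarate; C9 by base equilibration to the equatorial chain; C3 in the radical closure (equatorial carbinol).

Key step: step 4

Remark on the chemistry: C3 is carried through the key step as a primary silyl ether (alcohol level), because the acylating Lewis acid of step 5 should exchange a silyl ether for an acetate but would open an acetal unselectively.
Remark: labdane numbering (C1–C17) is used for all intermediates; compound 4 and Bu3SnCH2OH are taken as purchasable.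

**Route**

Step 1
Reactants: 1 methyl hydrogen (R)-3-methylglutarate
Product: 2 methyl (R)-5-hydroxy-3-methylpentanoate
Conditions: BH3·SMe2 (1.1 equiv), THF, −10 °C → rt; MeOH quench, aqueous work-up; used crude
Reagents that add atoms: none
Why: Borane reduces a carboxylic acid much faster than an ester (chemoselective borane reduction), so only the future C11 becomes CH2OH, the stereocentre (later C13) is untouched, and immediate use of the crude alcohol forestalls lactonisation.

Step 2
Reactants: 2 methyl (R)-5-hydroxy-3-methylpentanoate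
Product: 3 methyl (S)-5-iodo-3-methylpentanoate
Conditions: I2, PPh3, imidazole, CH2Cl2, 0 °C → rt
Reagents that add atoms: iodine, II
Why: The Appel reaction converts the primary alcohol into the iodide under neutral conditions that leave the ester and the stereocentre alone (the descriptor changes only through CIP priority).

Step 3
Reactants: 4 (3-bromopropoxy)(tert-butyl)dimethylsilane
Product: 5 [3-(tert-butyldimethylsilyloxy)propyl]magnesium bromide
Conditions: Mg turnings (activated with a crystal of I2), THF, rt → 40 °C; titrated and used as a THF solution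
Reagents that add atoms: magnesium, [Mg]
Why: Grignard formation from an unhindered primary bromide is routine and the silyl ether is inert to the organomagnesium centre.

Step 4
Reactants: 6 (1S,5S)-(−)-verbenone; 5 [3-(tert-butyldimethylsilyloxy)propyl]magnesium bromide; 3 methyl (S)-5-iodo-3-methylpentanoate
Product: 8 methyl (3R)-5-{(1S,3R,4R,5R)-4-[3-(tert-butyldimethylsilyloxy)propyl]-4,6,6-trimethyl-2-oxobicyclo[3.1.1]heptan-3-yl}-3-methylpentanoate, via bromomagnesium enolate 7 (not isolated)
Conditions: CuBr·SMe2 (20 mol %), THF/Me2S, −40 °C, slow addition of 5 (1.2 equiv) to 6; then 3 (2.0 equiv), hexamethylphosphoramide (4 equiv), −40 °C → rt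
Reagents that add atoms: none
Why: The Grignard reagent 5 transmetalates to a monovalent-copper ate species that adds to the β-carbon C10 of the enone (π-complex, trivalent-copper σ-adduct, reductive elimination) to give the bromomagnesium enolate 7, which is then alkylated at C9 by the primary iodide 3 in an SN2 reaction accelerated by hexamethylphosphoramide. The closest known reaction type is the copper-catalysed conjugate addition of Grignard reagents to β,β-disubstituted enones with in-situ alkylation of the enolate (three-component coupling), and organocopper additions to verbenone are established. No ring is closed: the step forms the two skeletal bonds C1–C10 and C9–C11. The C10 stereocentre is set by the gem-dimethyl bridge (C4 and its methyl group lie over one face of the enone), so C1 enters anti to C4, which later gives the trans ring fusion with the verbenone methyl as the angular methyl group. The C9 stereocentre is set by the same bridge, the iodide approaching anti to it and cis to the C1 chain; this is the C9 epimer of the target and is inverted by equilibration in step 6. The step needs 1,4- over 1,2-addition (copper, slow addition of 5 at low temperature) and clean mono-C-alkylation, which the substrate supports because the bridgehead C7 cannot enolise (Bredt's rule), so the enolate is regiostable, cannot be alkylated twice at a C9 flanked by quaternary C10, and can be left with excess iodide until consumed.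

Step 5
Reactants: 8 the C9-alkylated, C10-quaternary verbanone
Product: 9 methyl (3R)-5-[(1R,5R,6R)-2-acetoxy-6-(3-acetoxypropyl)-6-methyl-5-(prop-1-en-2-yl)cyclohex-2-en-1-yl]-3-methylpentanoate (C7=C8 enol acetate, C5 isopropenyl, C3 acetate)
Conditions: BF3·OEt2 (3 equiv), Zn(OAc)2 (0.5 equiv), Ac2O, 0 °C → rt
Reagents that add atoms: acetic anhydride, CC(=O)OC(C)=O
Why: Lewis-acid activation of the C8 carbonyl should heterolyse the strained C4–C7 bond (acid-mediated cyclobutane cleavage of a pinane-type ketone), the tertiary C4 cation losing a methyl proton to give the C5 isopropenyl group while the enol is trapped regiospecifically as the C7=C8 acetate and the same medium exchanges the primary silyl ether for an acetate (acetolysis); C5, C9, C10 and C13 are not involved.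

Step 6
Reactants: 9 the dienyl diacetate
Product: 10 methyl (3R)-5-[(1S,2R,3R)-2-(3-hydroxypropyl)-2-methyl-6-oxo-3-(prop-1-en-2-yl)cyclohexyl]-3-methylpentanoate (C8 ketone, C3 primary alcohol, C9 inverted)
Conditions: NaOMe (0.3 equiv), MeOH, 0 °C → 45 °C, continued until the C9 epimer ratio no longer changes
Reagents that add atoms: none
Why: Zemplén-type transesterification removes both acetates (the methyl ester is degenerate in methanol), and the freed C8 ketone equilibrates through its C8–C9 enolate to the epimer whose C11 chain is equatorial, cis to the C10 methyl and trans to C1, because the axial chain would meet H-5 and H-7 (thermodynamic epimerisation, which sets C9).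

Step 7
Reactants: 10 the hydroxy ketone
Product: 11 methyl (3R)-3-methyl-5-[(1S,2R,3R)-2-methyl-6-oxo-2-(3-oxopropyl)-3-(prop-1-en-2-yl)cyclohexyl]pentanoate (C3 aldehyde)
Conditions: TEMPO (10 mol %), PhI(OAc)2 (1.1 equiv), CH2Cl2, rt; used without storage
Reagents that add atoms: none
Why: Oxoammonium oxidation (TEMPO/PhI(OAc)2) stops at the aldehyde and leaves the isopropenyl group, the ketone and the α-stereocentre C9 alone under near-neutral conditions.

Step 8
Reactants: 11 the keto aldehyde
Product: 12 methyl (3R)-5-[(1S,4aS,6R,8aR)-6-hydroxy-5,5,8a-trimethyl-2-oxodecahydronaphthalen-1-yl]-3-methylpentanoate (trans-decalin, equatorial C3–OH, C8 ketone)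
Conditions: Fe(acac)3 (50 mol %), PhSiH3 (2.5 equiv), degassed EtOH (0.02 M), 60 °C
Reagents that add atoms: none
Why: Hydrogen-atom transfer from the iron hydride to the isopropenyl CH2 gives the tertiary C4 radical, which should add 6-exo to the C3 aldehyde through a chair that fuses ring A trans (C5 and C10 are already fixed) and places the carbinol oxygen equatorial, the alkoxy radical then being reduced (metal-hydride hydrogen-atom-transfer radical cyclisation of an alkene onto a carbonyl group, favoured here over the transannular attack on the C8 ketone, which needs a boat).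

Step 9
Reactants: 12 the hydroxy decalone
Product: 13 methyl (3R)-3-methyl-5-[(1S,4aS,6R,8aR)-5,5,8a-trimethyl-2-oxo-6-(triethylsilyloxy)decahydronaphthalen-1-yl]pentanoate
Conditions: Et3SiCl (1.5 equiv), imidazole, DMAP (cat.), DMF, rt
Reagents that add atoms: chlorotriethylsilane, CC[Si](Cl)(CC)CC
Why: Standard silylation masks the C3 hydroxyl so that it is neither deprotonated nor sulfonylated in step 10, under conditions too mild to disturb C9.

Step 10
Reactants: 13 the silyl-protected decalone
Product: 15 methyl (3R)-3-methyl-5-[(1S,4aS,6R,8aR)-5,5,8a-trimethyl-6-(triethylsilyloxy)-2-(trifluoromethylsulfonyloxy)-1,4,4a,5,6,7,8,8a-octahydronaphthalen-1-yl]pentanoate, via potassium enolate 14 (not isolated)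
Conditions: KN(SiMe3)2 (1.1 equiv), THF, −78 °C; then PhNTf2 (1.2 equiv), −78 → 0 °C
Reagents that add atoms: N-phenylbis(trifluoromethanesulfonimide), O=S(=O)(N(c1ccccc1)S(=O)(=O)C(F)(F)F)C(F)(F)F
Why: The hindered amide base removes the accessible C7 proton rather than the tertiary C9–H next to quaternary C10 (kinetic enolate formation; the ketone is several pKa units more acidic than the ester), and O-triflation fixes the C7=C8 double bond without touching C9.

Step 11
Reactants: 15 the C7-ene C8 triflate
Product: 16 methyl (3R)-5-[(1S,4aS,6R,8aS)-2-(hydroxymethyl)-5,5,8a-trimethyl-6-(triethylsilyloxy)-1,4,4a,5,6,7,8,8a-octahydronaphthalen-1-yl]-3-methylpentanoate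
Conditions: Bu3SnCH2OH (1.5 equiv), Pd(PPh3)4 (10 mol %), LiCl (3 equiv), 1,4-dioxane, 100 °C
Reagents that add atoms: (tributylstannyl)methanol, OC[Sn](CCCC)(CCCC)CCCC
Why: Stille coupling of an enol triflate with the hydroxymethylstannane (oxidative addition to zerovalent palladium, chloride exchange, transmetalation, reductive elimination) installs C17 as CH2OH with the double bond held at C7=C8 and tolerates the ester and silyl ether.

Step 12
Reactants: 16 the silyl-protected diol ester
Product: 17 methyl (3R)-5-[(1S,4aS,6R,8aS)-6-hydroxy-2-(hydroxymethyl)-5,5,8a-trimethyl-1,4,4a,5,6,7,8,8a-octahydronaphthalen-1-yl]-3-methylpentanoate (target)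
Conditions: HF·pyridine, THF/pyridine, 0 °C → rt
Reagents that add atoms: none
Why: Fluoride-driven cleavage of the Si–O bond frees the C3 hydroxyl under conditions that spare the allylic alcohol, the trisubstituted alkene and the methyl ester.

**Compound list**

1 | methyl hydrogen (R)-3-methylglutarate | COC(=O)C[C@H](C)CC(=O)O | starting material
2 | methyl (R)-5-hydroxy-3-methylpentanoate | COC(=O)C[C@H](C)CCO | intermediate
3 | methyl (S)-5-iodo-3-methylpentanoate | COC(=O)C[C@H](C)CCI | intermediate
4 | (3-bromopropoxy)(tert-butyl)dimethylsilane | BrCCCO[Si](C)(C)C(C)(C)C | starting material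
5 | [3-(tert-butyldimethylsilyloxy)propyl]magnesium bromide | Br[Mg]CCCO[Si](C)(C)C(C)(C)C | intermediate
6 | (1S,5S)-(−)-verbenone, (1S,5S)-4,6,6-trimethylbicyclo[3.1.1]hept-3-en-2-one | O=C1C=C(C)[C@@H]2C[C@H]1C2(C)C | starting material
7 | bromomagnesium C8=C9 enolate of the C10 adduct (C1 chain anti to the gem-dimethyl bridge) | Br[Mg]OC1=C[C@](C)(CCCO[Si](C)(C)C(C)(C)C)[C@@H]2C[C@H]1C2(C)C | intermediate
8 | methyl (3R)-5-{(1S,3R,4R,5R)-4-[3-(tert-butyldimethylsilyloxy)propyl]-4,6,6-trimethyl-2-oxobicyclo[3.1.1]heptan-3-yl}-3-methylpentanoate (C1 and C11 chains both anti to the bridge) | O=C1[C@H](CC[C@@H](C)CC(=O)OC)[C@](C)(CCCO[Si](C)(C)C(C)(C)C)[C@@H]2C[C@H]1C2(C)C | intermediate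
9 | methyl (3R)-5-[(1R,5R,6R)-2-acetoxy-6-(3-acetoxypropyl)-6-methyl-5-(prop-1-en-2-yl)cyclohex-2-en-1-yl]-3-methylpentanoate | CC(=O)OC1=CC[C@H](C(C)=C)[C@@](C)(CCCOC(C)=O)[C@H]1CC[C@@H](C)CC(=O)OC | intermediate
10 | methyl (3R)-5-[(1S,2R,3R)-2-(3-hydroxypropyl)-2-methyl-6-oxo-3-(prop-1-en-2-yl)cyclohexyl]-3-methylpentanoate | O=C1CC[C@H](C(C)=C)[C@@](C)(CCCO)[C@@H]1CC[C@@H](C)CC(=O)OC | intermediate
11 | methyl (3R)-3-methyl-5-[(1S,2R,3R)-2-methyl-6-oxo-2-(3-oxopropyl)-3-(prop-1-en-2-yl)cyclohexyl]pentanoate | O=C1CC[C@H](C(C)=C)[C@@](C)(CCC=O)[C@@H]1CC[C@@H](C)CC(=O)OC | intermediate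
12 | methyl (3R)-5-[(1S,4aS,6R,8aR)-6-hydroxy-5,5,8a-trimethyl-2-oxodecahydronaphthalen-1-yl]-3-methylpentanoate | COC(=O)C[C@H](C)CC[C@@H]1C(=O)CC[C@@H]2C(C)(C)[C@H](O)CC[C@@]12C | intermediate
13 | methyl (3R)-3-methyl-5-[(1S,4aS,6R,8aR)-5,5,8a-trimethyl-2-oxo-6-(triethylsilyloxy)decahydronaphthalen-1-yl]pentanoate | COC(=O)C[C@H](C)CC[C@@H]1C(=O)CC[C@@H]2C(C)(C)[C@H](O[Si](CC)(CC)CC)CC[C@@]12C | intermediate
14 | potassium C7=C8 enolate of 13 | COC(=O)C[C@H](C)CC[C@@H]1C(O[K])=CC[C@@H]2C(C)(C)[C@H](O[Si](CC)(CC)CC)CC[C@@]12C | intermediate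
15 | methyl (3R)-3-methyl-5-[(1S,4aS,6R,8aR)-5,5,8a-trimethyl-6-(triethylsilyloxy)-2-(trifluoromethylsulfonyloxy)-1,4,4a,5,6,7,8,8a-octahydronaphthalen-1-yl]pentanoate | COC(=O)C[C@H](C)CC[C@@H]1C(OS(=O)(=O)C(F)(F)F)=CC[C@@H]2C(C)(C)[C@H](O[Si](CC)(CC)CC)CC[C@@]12C | intermediate
16 | methyl (3R)-5-[(1S,4aS,6R,8aS)-2-(hydroxymethyl)-5,5,8a-trimethyl-6-(triethylsilyloxy)-1,4,4a,5,6,7,8,8a-octahydronaphthalen-1-yl]-3-methylpentanoate | COC(=O)C[C@H](C)CC[C@@H]1C(CO)=CC[C@@H]2C(C)(C)[C@H](O[Si](CC)(CC)CC)CC[C@@]12C | intermediate
17 | methyl (3R)-5-[(1S,4aS,6R,8aS)-6-hydroxy-2-(hydroxymethyl)-5,5,8a-trimethyl-1,4,4a,5,6,7,8,8a-octahydronaphthalen-1-yl]-3-methylpentanoate; labdane numbering 3R,5S,9S,10S,13R | COC(=O)C[C@H](C)CC[C@@H]1C(CO)=CC[C@@H]2C(C)(C)[C@H](O)CC[C@@]12C | target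

**Step count**

Total: 12 steps. Longest linear sequence: 11 steps (1 → 2 → 3 → 8 → … → 17; from verbenone 6 it is 9 steps).

**Steps most likely to fail**

1. Step 4. The C-alkylation of the hindered bromomagnesium enolate (C9 lies beside the new quaternary C10) may be slow, so that proton quench, O-alkylation or attack of residual Grignard reagent on the ester of 3 competes. Fallback, from 6 back to 8: the enolate 7 is generated as in step 4 and trapped at −78 °C with methyl (R)-3-methyl-5-oxopentanoate F1 (from 2 with TEMPO/PhI(OAc)2), an aldol addition that is much less sensitive to hindrance than an SN2 alkylation, to give the β-hydroxy ketone F2. Mesylation (MsCl, Et3N, CH2Cl2) gives the mesylate F3, and DBU eliminates it to the C9=C11 enone F4. Hydrogenation (H2, Pd/C, EtOAc) should deliver hydrogen anti to the bridge and give first the C9 epimer of 8 F5, which NaOMe in MeOH equilibrates to 8.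

2. Step 5. The C4 cation may be captured by acetate, or lose a proton into the ring after hydride shift (loss of the C5 configuration), instead of losing a methyl proton. Fallback, from 8 back to 11: the cleavage is run with Zn(OAc)2 in excess in Ac2O/AcOH so that the cation is steered wholly to capture, giving the triacetate F6 with a tertiary acetate at C4. NaOMe in MeOH at 50 °C removes the three acetates and equilibrates C9 to give the keto diol F7. TEMPO/PhI(OAc)2 oxidises only the primary alcohol to the hydroxy keto aldehyde F8. Syn-dehydration of the tertiary alcohol with the Burgess reagent (methyl N-(triethylammoniosulfonyl)carbamate, benzene, 50 °C) then forms the isopropenyl group by loss of a methyl proton and returns 11.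

3. Step 8. The addition of the C4 radical to the aldehyde may show poor facial selectivity (axial versus equatorial carbinol), and simple reduction of the radical may compete if the reversible addition is slow. Fallback, from 11 back to 12: the cyclisation is run without regard to C3, so that 12 is obtained together with its axial C3 epimer F9. The mixture is oxidised (Dess–Martin periodinane, NaHCO3, CH2Cl2) to the 3,8-dione F10. NaBH4 (1 equiv, MeOH/CH2Cl2, −40 °C) then reduces the 4,4-dimethyl 3-ketone by axial hydride delivery to the equatorial alcohol, the C8 ketone being shielded by the syn-axial C10 methyl group and the C9 chain, which returns 12.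

**Further compounds**

F1 | step 4 | methyl (R)-3-methyl-5-oxopentanoate | COC(=O)C[C@H](C)CC=O
F2 | step 4 | aldol adduct of 7 and F1 (β-hydroxy ketone, C11 carbinol as a mixture) | O=C1[C@H](C(O)C[C@@H](C)CC(=O)OC)[C@](C)(CCCO[Si](C)(C)C(C)(C)C)[C@@H]2C[C@H]1C2(C)C
F3 | step 4 | C11 mesylate of F2 | O=C1[C@H](C(OS(C)(=O)=O)C[C@@H](C)CC(=O)OC)[C@](C)(CCCO[Si](C)(C)C(C)(C)C)[C@@H]2C[C@H]1C2(C)C
F4 | step 4 | C9=C11 enone (alkene geometry not controlled) | O=C1C(=CC[C@@H](C)CC(=O)OC)[C@](C)(CCCO[Si](C)(C)C(C)(C)C)[C@@H]2C[C@H]1C2(C)C
F5 | step 4 | C9 epimer of 8 (C11 chain syn to the bridge) | O=C1[C@@H](CC[C@@H](C)CC(=O)OC)[C@](C)(CCCO[Si](C)(C)C(C)(C)C)[C@@H]2C[C@H]1C2(C)C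
F6 | step 5 | triacetate (C7=C8 enol acetate, C3 acetate, tertiary C4 acetate) | CC(=O)OC1=CC[C@H](C(C)(C)OC(C)=O)[C@@](C)(CCCOC(C)=O)[C@H]1CC[C@@H](C)CC(=O)OC
F7 | step 5 | keto diol (C8 ketone, C3 primary alcohol, C4 tertiary alcohol, C9 equilibrated) | O=C1CC[C@H](C(C)(C)O)[C@@](C)(CCCO)[C@@H]1CC[C@@H](C)CC(=O)OC
F8 | step 5 | hydroxy keto aldehyde (C3 aldehyde, C4 tertiary alcohol) | O=C1CC[C@H](C(C)(C)O)[C@@](C)(CCC=O)[C@@H]1CC[C@@H](C)CC(=O)OC
F9 | step 8 | C3 epimer of 12 (axial hydroxyl) | COC(=O)C[C@H](C)CC[C@@H]1C(=O)CC[C@@H]2C(C)(C)[C@@H](O)CC[C@@]12C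
F10 | step 8 | 3,8-dione | COC(=O)C[C@H](C)CC[C@@H]1C(=O)CC[C@@H]2C(C)(C)C(=O)CC[C@@]12C
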